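**Retrosynthetic overview**
1. The target is a trans-3,4-disubstituted oxolane (O1, C2, C3, C4, C5) in which both carbons next to O1 are bare CH2 groups, C3 carries the (R)-aryl carbinol carbon and C4 the guaiacyl CH2. C2–O1–C5 therefore maps onto the parent carbonyl ylide and C3–C4 onto an (E)-alkene that already holds both arms.
2. Endgame: global O-debenzylation ⇐ reagent-controlled reduction of the C3 aryl ketone ⇐ Weinreb amide plus aryllithium (carbinol carbon–aryl bond).
3. Key disconnection: C2–C3 and C4–C5 form together in a [3+2] cycloaddition of the ylide (from ClCH2OCH2SiMe3 and CsF) to an (E)-N-enoyl oxazolidinone; this closes the only ring made in the route.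
4. The enoyl imide comes from cross-metathesis of O-benzyl eugenol with the N-acryloyl auxiliary.
5. Two design points: both phenols are benzyl ethers, because an aryl silyl ether is not expected to survive excess fluoride and the phenoxide released would isomerise the dipolarophile; the auxiliary is (R)-4-benzyl, for the reason in the remark below.

Key step: step 5

Remark on the chemistry (assumption): CsF in MeCN is taken to leave the imide unchelated, so it reacts through the anti-carbonyl s-cis rotamer, whose open face is the reverse of that of a chelated imide. On this model the (R)-auxiliary, not the (S), leads to (3R,4R).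

**Route**

Step 1
Reactants: 1 eugenol (4-allyl-2-methoxyphenol)
Product: 2 4-allyl-1-(benzyloxy)-2-methoxybenzene
Conditions: BnBr, K2CO3, acetone, reflux
Reagents that add atoms: benzyl bromide, BrCc1ccccc1
Why: Williamson ether synthesis on the phenoxide; the benzyl ether is inert to the fluoride, organolithium and borane used later, and the allyl group is untouched.

Step 2
Reactants: 3 (R)-4-benzyloxazolidin-2-one; 4 acryloyl chloride
Product: 6 (R)-3-acryloyl-4-benzyloxazolidin-2-one, via N-lithio oxazolidinone 5 (not isolated)
Conditions: n-BuLi, THF, −78 °C; then 4, −78 to 0 °C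
Reagents that add atoms: n-butyllithium, [Li]CCCC (lithium only in intermediate 5)
Why: N-acylation of the lithium amide by the acid chloride (imide formation) at low temperature and short contact time to limit acrylate polymerisation; the auxiliary stereocentre is not involved.

Step 3
Reactants: 2 4-allyl-1-(benzyloxy)-2-methoxybenzene; 6 (R)-3-acryloyl-4-benzyloxazolidin-2-one
Product: 7 (R)-4-benzyl-3-[(E)-4-(4-benzyloxy-3-methoxyphenyl)but-2-enoyl]oxazolidin-2-one
Conditions: second-generation Hoveyda–Grubbs catalyst RuCl2(H2IMes)(=CH-C6H4-2-O-i-Pr) (5 mol%), 1,4-benzoquinone (10 mol%), 2 (2 equiv), CH2Cl2, 40 °C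
Reagents that add atoms: none
Why: Olefin cross-metathesis between a readily homodimerising allylarene and an electron-poor acryloyl imide that does not homodimerise should favour the cross product as the (E)-isomer, with benzoquinone suppressing ruthenium hydride migration of the allyl double bond.

Step 4
Reactants: 8 (trimethylsilyl)methanol; 9 paraformaldehyde
Product: 10 chloromethyl trimethylsilylmethyl ether
Conditions: (CH2O)n, HCl (g), neat, 0 °C; CaCl2; distilled and used fresh
Reagents that add atoms: hydrogen chloride, Cl
Why: Chloromethylation of an alcohol (hemiacetal formation, then substitution of the hemiacetal OH by chloride), the standard preparation of α-chloro ethers, under which the Si–CH2 bond is stable.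

Step 5
Reactants: 7 (R)-4-benzyl-3-[(E)-4-(4-benzyloxy-3-methoxyphenyl)but-2-enoyl]oxazolidin-2-one; 10 chloromethyl trimethylsilylmethyl ether
Product: 12 (R)-4-benzyl-3-{[(3R,4R)-4-(4-benzyloxy-3-methoxybenzyl)oxolan-3-yl]carbonyl}oxazolidin-2-one, via carbonyl ylide 11 (not isolated)
Conditions: CsF (anhydrous, 4 equiv), 10 (3 equiv, slow addition), MeCN, 0 °C to rt; chromatography to remove the (3S,4S) diastereomer
Reagents that add atoms: none
Why: Proposed new method: fluoride attacks silicon of 10 and chloride leaves, releasing the parent carbonyl ylide 11, which adds as a 4π-electron dipole across the electron-poor Cα=Cβ bond of 7 in a concerted suprafacial [3+2] cycloaddition whose closest known relatives are the CsF-induced additions of this same ylide to acrylates, fumarates and enones (racemic) and the additions of the analogous non-stabilised azomethine ylide to N-enoyl oxazolidinones; face control of the carbonyl ylide by an imide auxiliary is the part without precedent. The oxolane closes by intermolecular cycloaddition, C2–C3 and C4–C5 forming together, with the imide lowering the alkene LUMO toward the electron-rich dipole. C3 and C4 come out trans because the (E) geometry is transferred stereospecifically. Their absolute configuration is set by the (R)-benzyl group: in the unchelated anti-carbonyl s-cis rotamer it lies on the Cα-Re/Cβ-Si side, so the ylide should add to the Cα-Si/Cβ-Re face and give (3R,4R). Because the benzyl group is remote from the alkene in this rotamer the bias may be modest, and the (3S,4S) diastereomer would be removed by chromatography or crystallisation, the auxiliary serving also as a resolving handle. The step needs cycloaddition to outrun deprotonation of the acidic ArCH2 (which would move the alkene into conjugation with the arene), and this is served by slow release of the short-lived ylide at 0 °C over anhydrous CsF and by the absence of any fluoride-labile phenol protection.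

Step 6
Reactants: 12 (R)-4-benzyl-3-{[(3R,4R)-4-(4-benzyloxy-3-methoxybenzyl)oxolan-3-yl]carbonyl}oxazolidin-2-one
Product: 14 (3R,4R)-4-(4-benzyloxy-3-methoxybenzyl)oxolane-3-carboxylic acid, via peroxy acid 13 (not isolated)
Conditions: LiOH, H2O2 (30% aq), THF/H2O, 0 °C; Na2SO3 (aq); HCl (aq) to pH 2
Reagents that add atoms: hydrogen peroxide, OO
Why: Hydroperoxide cleavage of the N-acyl oxazolidinone, in which the α-effect nucleophile attacks the exocyclic carbonyl even of an α-branched imide and sulfite reduces the peracid; 0 °C should leave C3 untouched, and trans is in any case the more stable arrangement.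

Step 7
Reactants: 14 (3R,4R)-4-(4-benzyloxy-3-methoxybenzyl)oxolane-3-carboxylic acid
Product: 16 (3R,4R)-4-(4-benzyloxy-3-methoxybenzyl)-N-methoxy-N-methyloxolane-3-carboxamide, via acyl imidazolide 15 (not isolated)
Conditions: 1,1'-carbonyldiimidazole, CH2Cl2, rt; then MeNHOMe·HCl, rt
Reagents that add atoms: N,O-dimethylhydroxylamine hydrochloride, CNOC.Cl; 1,1'-carbonyldiimidazole, O=C(n1ccnc1)n1ccnc1 (imidazolyl only in intermediate 15)
Why: Amide coupling through the acyl imidazolide gives the Weinreb amide under conditions too weakly basic to epimerise C3.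

Step 8
Reactants: 17 4-bromo-2-methoxyphenol
Product: 18 1-(benzyloxy)-4-bromo-2-methoxybenzene
Conditions: BnBr, K2CO3, DMF, rt
Reagents that add atoms: benzyl bromide, BrCc1ccccc1
Why: Williamson ether synthesis; the benzyl ether tolerates bromine–lithium exchange at −78 °C.

Step 9
Reactants: 18 1-(benzyloxy)-4-bromo-2-methoxybenzene; 16 (3R,4R)-4-(4-benzyloxy-3-methoxybenzyl)-N-methoxy-N-methyloxolane-3-carboxamide
Product: 21 (4-benzyloxy-3-methoxyphenyl)[(3R,4R)-4-(4-benzyloxy-3-methoxybenzyl)oxolan-3-yl]methanone, via aryllithium 19 (not isolated), via tetrahedral lithium alkoxide 20 (not isolated)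
Conditions: 18 (1.3 equiv), n-BuLi, THF, −78 °C; then 16, −78 to −40 °C; NH4Cl (aq)
Reagents that add atoms: n-butyllithium, [Li]CCCC (lithium only in intermediates 19 and 20)
Why: Bromine–lithium exchange followed by Weinreb ketone synthesis, in which the chelated tetrahedral adduct 20 persists until the quench so that only one aryl group adds, and the trans C3/C4 arrangement is the stable one.

Step 10
Reactants: 21 (4-benzyloxy-3-methoxyphenyl)[(3R,4R)-4-(4-benzyloxy-3-methoxybenzyl)oxolan-3-yl]methanone
Product: 22 (R)-(4-benzyloxy-3-methoxyphenyl)[(3R,4R)-4-(4-benzyloxy-3-methoxybenzyl)oxolan-3-yl]methanol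
Conditions: (S)-1-methyl-3,3-diphenyltetrahydro-1H,3H-pyrrolo[1,2-c][1,3,2]oxazaborole [(S)-Me-CBS] (0.5 equiv), BH3·SMe2, THF, −20 °C; MeOH
Reagents that add atoms: none
Why: Corey–Bakshi–Shibata reduction, in which the ketone binds the ring boron of the (S)-oxazaborolidine·BH3 complex anti to the larger aryl group and hydride is delivered through a six-membered transition state to give the (R)-carbinol [the sense in which acetophenone gives (R)-1-phenylethanol; O > aryl > C3 keeps the descriptor], reagent control being relied on because the Felkin–Anh preference of C3 (C4 as the large group) is expected to favour the (S)-epimer.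

Step 11
Reactants: 22 (R)-(4-benzyloxy-3-methoxyphenyl)[(3R,4R)-4-(4-benzyloxy-3-methoxybenzyl)oxolan-3-yl]methanol
Product: 23 (R)-(4-hydroxy-3-methoxyphenyl)[(3R,4R)-4-(4-hydroxy-3-methoxybenzyl)oxolan-3-yl]methanol (CNP0234428.1)
Conditions: H2 (1 atm), Pd/C (10%), EtOAc, rt; stopped after uptake of two equivalents
Reagents that add atoms: none
Why: Hydrogenolysis of aryl benzyl ethers on Pd/C in a neutral solvent is much faster than C–O cleavage of the secondary benzylic alcohol, and none of the three stereocentres is touched.

**Compound list**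
1 | eugenol (4-allyl-2-methoxyphenol) | C=CCc1ccc(O)c(OC)c1 | starting material
2 | 4-allyl-1-(benzyloxy)-2-methoxybenzene | C=CCc1ccc(OCc2ccccc2)c(OC)c1 | intermediate
3 | (R)-4-benzyloxazolidin-2-one | O=C1N[C@H](Cc2ccccc2)CO1 | starting material
4 | acryloyl chloride | C=CC(=O)Cl | starting material
5 | N-lithio-(R)-4-benzyloxazolidin-2-one (not isolated) | [Li]N1[C@H](Cc2ccccc2)COC1=O | intermediate
6 | (R)-3-acryloyl-4-benzyloxazolidin-2-one | C=CC(=O)N1[C@H](Cc2ccccc2)COC1=O | intermediate
7 | (R)-4-benzyl-3-[(E)-4-(4-benzyloxy-3-methoxyphenyl)but-2-enoyl]oxazolidin-2-one | COc1cc(C/C=C/C(=O)N2[C@H](Cc3ccccc3)COC2=O)ccc1OCc1ccccc1 | intermediate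
8 | (trimethylsilyl)methanol | C[Si](C)(C)CO | starting material
9 | paraformaldehyde (polymer; formaldehyde unit given) | C=O | starting material
10 | chloromethyl trimethylsilylmethyl ether | C[Si](C)(C)COCCl | intermediate
11 | parent carbonyl ylide, formaldehyde O-methylide (not isolated) | [CH2-][O+]=C | intermediate
12 | (R)-4-benzyl-3-{[(3R,4R)-4-(4-benzyloxy-3-methoxybenzyl)oxolan-3-yl]carbonyl}oxazolidin-2-one | COc1cc(C[C@H]2COC[C@@H]2C(=O)N2[C@H](Cc3ccccc3)COC2=O)ccc1OCc1ccccc1 | intermediate
13 | (3R,4R)-4-(4-benzyloxy-3-methoxybenzyl)oxolane-3-carboperoxoic acid (not isolated) | COc1cc(C[C@H]2COC[C@@H]2C(=O)OO)ccc1OCc1ccccc1 | intermediate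
14 | (3R,4R)-4-(4-benzyloxy-3-methoxybenzyl)oxolane-3-carboxylic acid | COc1cc(C[C@H]2COC[C@@H]2C(=O)O)ccc1OCc1ccccc1 | intermediate
15 | 1-{[(3R,4R)-4-(4-benzyloxy-3-methoxybenzyl)oxolan-3-yl]carbonyl}imidazole (not isolated) | COc1cc(C[C@H]2COC[C@@H]2C(=O)n2ccnc2)ccc1OCc1ccccc1 | intermediate
16 | (3R,4R)-4-(4-benzyloxy-3-methoxybenzyl)-N-methoxy-N-methyloxolane-3-carboxamide | COc1cc(C[C@H]2COC[C@@H]2C(=O)N(C)OC)ccc1OCc1ccccc1 | intermediate
17 | 4-bromo-2-methoxyphenol | COc1cc(Br)ccc1O | starting material
18 | 1-(benzyloxy)-4-bromo-2-methoxybenzene | COc1cc(Br)ccc1OCc1ccccc1 | intermediate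
19 | (4-benzyloxy-3-methoxyphenyl)lithium (not isolated) | [Li]c1ccc(OCc2ccccc2)c(OC)c1 | intermediate
20 | lithium alkoxide of the tetrahedral adduct of 19 with 16, configuration at the new carbon undefined (not isolated) | COc1cc(C[C@H]2COC[C@@H]2C(O[Li])(N(C)OC)c2ccc(OCc3ccccc3)c(OC)c2)ccc1OCc1ccccc1 | intermediate
21 | (4-benzyloxy-3-methoxyphenyl)[(3R,4R)-4-(4-benzyloxy-3-methoxybenzyl)oxolan-3-yl]methanone | COc1cc(C[C@H]2COC[C@@H]2C(=O)c2ccc(OCc3ccccc3)c(OC)c2)ccc1OCc1ccccc1 | intermediate
22 | (R)-(4-benzyloxy-3-methoxyphenyl)[(3R,4R)-4-(4-benzyloxy-3-methoxybenzyl)oxolan-3-yl]methanol | COc1cc(C[C@H]2COC[C@@H]2[C@@H](O)c2ccc(OCc3ccccc3)c(OC)c2)ccc1OCc1ccccc1 | intermediate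
23 | (R)-(4-hydroxy-3-methoxyphenyl)[(3R,4R)-4-(4-hydroxy-3-methoxybenzyl)oxolan-3-yl]methanol | COc1cc(C[C@H]2COC[C@@H]2[C@@H](O)c2ccc(O)c(OC)c2)ccc1O | target

**Step count and risks**

Total step count: 11. Longest linear sequence: 8 steps (steps 1, 3, 5, 6, 7, 9, 10, 11, from eugenol to the target).

Steps most likely to fail:

1. Step 5. The facial discrimination may be weak, since the directing benzyl group sits far from the alkene in the unchelated rotamer. The double bond may also migrate under basic fluoride into conjugation with the arene before the ylide arrives. The fallback uses known chemistry, sets out from 2 and comes back at 12. Cross-metathesis of 2 with methyl acrylate over RuCl2(H2IMes)(=CH-C6H4-2-O-i-Pr) should give methyl (E)-4-(4-benzyloxy-3-methoxyphenyl)but-2-enoate F1, a plain enoate of the class for which the cycloaddition of 11 is established and whose γ-CH2 is less acidic than that of the imide. Ylide 11 (from 10 and CsF in MeCN) should add to it to give racemic trans methyl 4-(4-benzyloxy-3-methoxybenzyl)oxolane-3-carboxylate F2. Saponification (LiOH, THF/H2O) should give racemic trans 4-(4-benzyloxy-3-methoxybenzyl)oxolane-3-carboxylic acid F3. Activation with t-BuCOCl and Et3N gives the mixed pivalic anhydride F4, which acylates the lithiated auxiliary 5. The two enantiomers thereby become 12 and its diastereomer (R)-4-benzyl-3-{[(3S,4S)-4-(4-benzyloxy-3-methoxybenzyl)oxolan-3-yl]carbonyl}oxazolidin-2-one F5, to be separated by chromatography or crystallisation, so the auxiliary acts as a resolving agent.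

2. Step 10. Catalyst control may be eroded by the adjacent C3 stereocentre (mismatched pairing), giving carbinol epimers. The fallback sets out from 16 and comes back at 22, and swaps the roles of hydride and aryl. Reduction of 16 with i-Bu2AlH (THF, −78 °C) should give (3R,4R)-4-(4-benzyloxy-3-methoxybenzyl)oxolane-3-carbaldehyde F6. Addition of aryllithium 19 at −78 °C then puts the aryl group where the hydride would have gone, so the same Felkin–Anh preference of C3 that opposes the ketone reduction should now favour the (R)-carbinol 22.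

3. Step 11. The benzylic C–OH bond may be hydrogenolysed, which becomes easier once the para-phenol is free and the catalyst surface is acidic. The fallback sets out from 21 and comes back at 23, and removes the benzyl groups before the carbinol exists. Hydrogenolysis of 21 (H2, Pd/C, EtOAc) should cleave both aryl benzyl ethers well before the electron-rich aryl ketone is reduced, giving (4-hydroxy-3-methoxyphenyl)[(3R,4R)-4-(4-hydroxy-3-methoxybenzyl)oxolan-3-yl]methanone F7. With the fluoride step already past, silylation (i-Pr3SiCl, imidazole, DMF) should give the bis(triisopropylsilyl) ether of the ketone F8. The reduction of step 10 applied to F8 should give the (R)-carbinol bis(triisopropylsilyl) ether F9, and Bu4NF buffered with AcOH in THF should release 23.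

Further compounds
F1 | step 5 | methyl (E)-4-(4-benzyloxy-3-methoxyphenyl)but-2-enoate | COC(=O)/C=C/Cc1ccc(OCc2ccccc2)c(OC)c1
F2 | step 5 | methyl trans-4-(4-benzyloxy-3-methoxybenzyl)oxolane-3-carboxylate (racemate, one enantiomer drawn) | COc1cc(C[C@H]2COC[C@@H]2C(=O)OC)ccc1OCc1ccccc1
F3 | step 5 | trans-4-(4-benzyloxy-3-methoxybenzyl)oxolane-3-carboxylic acid (racemate, one enantiomer drawn) | COc1cc(C[C@H]2COC[C@@H]2C(=O)O)ccc1OCc1ccccc1
F4 | step 5 | mixed anhydride of F3 with pivalic acid (racemate, one enantiomer drawn) | COc1cc(C[C@H]2COC[C@@H]2C(=O)OC(=O)C(C)(C)C)ccc1OCc1ccccc1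
F5 | step 5 | (R)-4-benzyl-3-{[(3S,4S)-4-(4-benzyloxy-3-methoxybenzyl)oxolan-3-yl]carbonyl}oxazolidin-2-one | COc1cc(C[C@@H]2COC[C@H]2C(=O)N2[C@H](Cc3ccccc3)COC2=O)ccc1OCc1ccccc1
F6 | step 10 | (3R,4R)-4-(4-benzyloxy-3-methoxybenzyl)oxolane-3-carbaldehyde | COc1cc(C[C@H]2COC[C@@H]2C=O)ccc1OCc1ccccc1
F7 | step 11 | (4-hydroxy-3-methoxyphenyl)[(3R,4R)-4-(4-hydroxy-3-methoxybenzyl)oxolan-3-yl]methanone | COc1cc(C[C@H]2COC[C@@H]2C(=O)c2ccc(O)c(OC)c2)ccc1O
F8 | step 11 | [3-methoxy-4-(triisopropylsilyloxy)phenyl]{(3R,4R)-4-[3-methoxy-4-(triisopropylsilyloxy)benzyl]oxolan-3-yl}methanone | COc1cc(C[C@H]2COC[C@@H]2C(=O)c2ccc(O[Si](C(C)C)(C(C)C)C(C)C)c(OC)c2)ccc1O[Si](C(C)C)(C(C)C)C(C)C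
F9 | step 11 | (R)-[3-methoxy-4-(triisopropylsilyloxy)phenyl]{(3R,4R)-4-[3-methoxy-4-(triisopropylsilyloxy)benzyl]oxolan-3-yl}methanol | COc1cc(C[C@H]2COC[C@@H]2[C@@H](O)c2ccc(O[Si](C(C)C)(C(C)C)C(C)C)c(OC)c2)ccc1O[Si](C(C)C)(C(C)C)C(C)C
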